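Thursday's substrate charge is 2.00 times Saturday's, but the product it ends with, 0.0224 M against 0.0182 M, is 1.23 times as much.

| flask | substrate | reagent | free catalyst | remark | time |
|---|---|---|---|---|---|
| Thursday's | 0.064 M | 0.115 M | 0.20 mM | run made earlier |  |
| Saturday's | 0.032 M | 0.115 M | 0.20 mM | run made earlier |  |
| Friday's | 0.048 M | 0.115 M | 0.20 mM | run made earlier |  |
| Wednesday's | 0.064 M | 0.115 M | 0.10 mM | run made earlier |  |
| alder | 0.064 M | 0.115 M (fed, over 4.0 min) | 0.20 mM | all else is in the flask from the start; the feed brings no volume worth counting | 5.0 min |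
| birch | 0.064 M | 0.115 M (in portions, 4, over 4.0 min) | 0.20 mM | first portion at the start, last at 4.0 min | 5.0 min |
| larch | 0.064 M (fed, over 4.0 min) | 0.115 M | 0.20 mM | all else is in the flask from the start; the feed brings no volume worth counting | 5.0 min |
| ash | 0.064 M | 0.115 M | 0.20 mM | everything together at the start | 5.0 min |

| run | time / min | product / % | homo dimer / % |
|---|---|---|---|
| Thursday's | 0.833 | 34.7 | 66.5 |
| Thursday's | 1.50 | 35.0 | 64.7 |
| Thursday's | 2.50 | 33.6 | 64.5 |
| Thursday's | 3.00 | 35.2 | 64.8 |
| Thursday's | 4.00 | 34.5 | 64.0 |
| Thursday's | 5.00 | 35.5 | 66.6 |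
| Saturday's | 0.500 | 51.3 | 42.8 |
| Saturday's | 1.00 | 57.0 | 43.9 |
| Saturday's | 1.50 | 56.5 | 44.6 |
| Saturday's | 2.00 | 56.3 | 44.7 |
| Saturday's | 2.50 | 57.1 | 43.2 |
| Saturday's | 3.00 | 57.3 | 43.2 |
| Friday's | 0.500 | 35.6 | 56.3 |
| Friday's | 1.00 | 43.3 | 56.4 |
| Friday's | 1.50 | 41.4 | 56.8 |
| Friday's | 2.00 | 42.5 | 58.2 |
| Friday's | 2.50 | 43.0 | 58.1 |
| Friday's | 3.00 | 43.9 | 55.5 |
| Wednesday's | 0.250 | 8.6 | 61.9 |
| Wednesday's | 0.833 | 21.8 | 76.2 |
| Wednesday's | 1.33 | 25.4 | 73.8 |
| Wednesday's | 2.00 | 24.1 | 72.8 |
| Wednesday's | 3.00 | 25.9 | 76.2 |

(each reading ± 1 percentage point)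

- a species is counted by the substrate in it: one homo dimer counts as two
- what was read earlier has a scatter of 1 percentage point, one standard deviation

1. the flask with the highest share of product in product plus homo dimer ("all alike" if they lie within 1.5 percentage points) (alder / birch / larch / ash / all alike)
2. share of product in product plus homo dimer at the end, alder
3. share of product in product plus homo dimer at the end, birch
4. share of product in product plus homo dimer at the end, larch
5. share of product in product plus homo dimer at the end, ash

We call the amount of product that a flask charged at the start ends with its ration, and take Thursday's as the reference. Of the extra substrate Thursday's run holds over Saturday's, 13.2% became product, so between these two runs the ration grows little with the substrate charged. Ash repeats Thursday's recipe, so we reckon its selectivity, the share of product, as ration over charge: 35.1%.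

How long does the ration take? Wednesday's first reading, scaled in proportion to free catalyst, which is our assumption, gives a product rate of 0.0440 M min⁻¹. The ration then takes 0.510 min.

What does slow addition do to that? In larch, one such span of feed brings 0.00816 M of substrate, 0.363 of a ration, so substrate arrives slower than product forms, and we put larch on top. In alder, the same span brings 12.7% of the reagent, against birch's first portion of 25.0%. If product rate follows reagent, we expect alder below birch and birch below ash, but we commit to no figures for them.

The forecast says larch, with 18% for alder, 22% for birch, 96% for larch and 35% for ash, and warns: “Reagent order was never varied, so this is an assumption.”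

The flasks give 18.0% for alder, 25.8% for birch, 99.9% for larch and 34.4% for ash, so larch stands highest.

    catalyst intermediate C ⇌ catalyst intermediate D (K = 0.678, k = 9.44 s⁻¹)
    substrate + catalyst intermediate B → catalyst intermediate C (k = 7530 L mol⁻¹ s⁻¹)
    reagent + free catalyst → catalyst intermediate A (k = 98.1 L mol⁻¹ s⁻¹)
    catalyst intermediate D → free catalyst + product (k = 100 s⁻¹)
    catalyst intermediate A → catalyst intermediate B (k = 8.15 s⁻¹)
    2 substrate → homo dimer (k = 1.01 L mol⁻¹ s⁻¹)

In alder, half of the homo dimer turnover is done by 0.0900 min, while half of the turnover from catalyst intermediate A to catalyst intermediate B takes until 0.746 min. At 0.0900 min, the loss to homo dimer uses 64 times the substrate that catalyst intermediate B takes up. Alder's ration is 0.0115 M, half of Thursday's. Divided by the 0.026 M of substrate in a neighbouring flask, otherwise alder's recipe, it gives 44.2%, and that flask stands at 37.7%.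

All runs stem from a simulated flask on assumed constants; noise was put on by code.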